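| setting | Saturday's | Friday's | flask |
|---|---|---|---|
| substrate | 0.050 M | 0.10 M | 0.050 M |
| temperature | 0 °C | −15 °C | 0 °C |
| remark | the very flask that is asked about, followed so far | run made earlier |  |
| time |  |  | 2.5 d |

Saturday's run (percent of the substrate charged)

| time / h | target / % | substrate / % |
|---|---|---|
| 6.00 | 28.1 | 0 |
| 12.0 | 27.3 | 0 |
| 20.0 | 27.1 | 0 |
| 25.0 | 26.9 | 0 |
| 30.0 | 26.8 | 0 |
| 40.0 | 27.0 | 0 |

Friday's run (percent of the substrate charged)

| time / d | target / % | substrate / % |
|---|---|---|
| 0.250 | 20.8 | 73.9 |
| 0.500 | 31.5 | 50.4 |
| 0.833 | 35.7 | 26.0 |
| 1.25 | 29.8 | 7.7 |
| 2.00 | 13.7 | 0.6 |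
| 4.00 | 8.0 | 0 |

(scatter of a reading: 0.3 percentage points)

- green: at 2.5 d take out 90% of the target then present, then wait 5.0 d
- blue: change nothing and wait 5.0 d more
- amber: at 2.5 d add substrate, 50.0% of the amount charged, then wait 5.0 d
- grey: at 2.5 d raise the temperature by 25 K, then wait 5.0 d

- target, in percent of the substrate first charged, at 2.5 d
- which option adds most target ("none" when 2 percentage points or less is all one gets) (green / blue / amber / grey / none)
- target present, with what was taken out counted in, in percent of the substrate first charged, after green
- target present, with what was taken out counted in, in percent of the substrate first charged, after grey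

- removed target is counted in
- additions bring no volume worth counting

- A level curve tempts me to call a reaction finished, but in Saturday's flask that is a trap, since a level line can also be two opposite flows in balance.
- Saturday's run looks contradictory: at 40.0 h substrate reads 0% and target reads 27.0%, so 73.0% of the charge stands somewhere unseen.
- Friday's colder run shows the way out: target reaches a reading of 35.7% at 0.833 d, then drops to 8.0% at 4.00 d, so target feeds the unseen part.
- Saturday's target reads between 26.8% and 27.3% from 12.0 h to 40.0 h, and a one-way drain empties its source, so I take the unseen part to flow back.
- I therefore carry K = 2.70, the balance ratio, unseen part over target as read on Saturday's level line at 40.0 h; making rules early and balance rules later, which is kinetic against thermodynamic control.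
- In the asked flask, target is then the pool (target plus unseen part) divided by 1 + K, which gives my estimate of 27.0% at 2.5 d, later than Saturday's last reading.
- Waiting 5.0 d is far longer than the 12.0 h by which Saturday's line reads level, so I expect each option to rebalance and blue to gain nothing.
- Green gives 44.7% with the removed part counted, and amber gains 14 percentage points.
- For grey, I take Friday's last reading as level, which gives a ratio of 11.5, hence a slope B = 6810 K of ln K against 1/T, with T the absolute temperature; after the rise of 25 K that estimate gives a ratio of 0.335 and 74.9% target, so I choose grey.
- The forecast, which reads “a first-order reversible step”, says 27% now, grey as best, 44.7% after green and 75% after grey.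
- The flask gives 27.0% now, 44.8% after green and 79.1% after grey; the gains are 18 points, 0 points, 14 points and 52 points for green, blue, amber and grey, so the best is grey.

    substrate → target, rate k1*[substrate]/(1 + ([substrate]/sat1)) (38.0 mM, k = 1.70 h⁻¹, Ea = 91.0 kJ mol⁻¹)
    target ⇌ isomer of the product (K = 2.70, k = 0.670 h⁻¹, Ea = 83.0 kJ mol⁻¹, ΔH = −63.0 kJ mol⁻¹)
    (constants at 0 °C)

- The unseen part is the isomer of the product, and its relaxation half-life with target, both directions together, is 0.755 h, far shorter than 2.5 d. The asked flask holds 27.0% target beside 73.0% isomer of the product at 2.50 d, and its answer stays within 5 points of itself from 0.31 d to 20 d at least, so a wrong "now" needs a look outside that span. For the flask kept at 25 °C, K = 2.70 scaled by B gives 0.335, so 74.9% target; the computed flask stands at 79.1%, higher.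

The data are calculated on assumed constants; the scatter is artificial.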